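**Plan**
1. Numbering of the open chain follows geranylgeraniol: C1 and C20 are the two CH2O carbons on the C2=C3 alkene, and C15 is the terminal gem-dimethyl carbon.
2. Retrosynthesis: (a) both acetates are removed, giving diol 9; (b) the ring bond between the ring CH (C10) and the gem-dimethyl carbon (C15) is cut and the ring alkene C11=C12 is returned to C10=C11, which opens the ring to the achiral tetraene diol 8; (c) the sp2–sp3 bond C3–C4 is cut to a homofarnesyl borane and (Z)-2-iodobut-2-ene-1,4-diol 6.
3. Enabling feature: the 2,6,6-trimethylcyclohex-2-enyl ring is a cyclised terminal isoprene unit. Its CMe2 carbon is the tertiary cation of a protonated isopropylidene group, and its CH and C(CH3)= carbons are the former C10=C11 alkene, so one proton can close it.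
4. Forward: farnesol gives the C16 tetraene 3; butynediol gives 6; hydroboration and Suzuki coupling join them to the C20 chain 8; a terpene cyclase closes the only ring (8 to 9); acetylation ends the route.
5. Stereochemistry: 6E and 10E come from farnesol, and 2E from trans-hydroalumination and stereoretentive coupling. The single stereocentre (S) is set in the ring closure by the enzyme, which also has to pick one of four alkenes, stop after one ring and place the ring alkene, a combination no small acid offers.

Key step: step 5

Assumption (chemistry): the facial sense of ring closure native to squalene–hopene cyclases (as in the first ring of hopene) corresponds to the (S) centre of the target, so no reversal of the enzyme's preference is needed; a variant that stops after the first ring is taken from an active-site library.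

**Step 1**
Reactants: 1 (2E,6E)-farnesol
Product: 2 (2E,6E)-farnesal
Conditions: PhI(OAc)2, 2,2,6,6-tetramethylpiperidin-1-oxyl (cat.), CH2Cl2, rt
Reagents that add atoms: none
Why: Oxoammonium-mediated oxidation of a primary allylic alcohol (nitroxyl catalyst, hypervalent iodine as terminal oxidant) should stop at the enal and leave the 2E geometry and the two remote trisubstituted alkenes untouched.

**Step 2**
Reactants: 2 (2E,6E)-farnesal
Product: 3 (3E,7E)-4,8,12-trimethyltrideca-1,3,7,11-tetraene
Conditions: Ph3PCH3Br, KOtBu, THF, 0 °C → rt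
Reagents that add atoms: methyltriphenylphosphonium bromide, C[P+](c1ccccc1)(c1ccccc1)c1ccccc1.[Br-]
Why: Wittig methylenation of the enal with the unstabilised ylide should add the terminal CH2 without touching the existing alkene, which becomes the 3E alkene of the 1,3-diene.

**Step 3**
Reactants: 4 2-butyne-1,4-diol
Product: 6 (Z)-2-iodobut-2-ene-1,4-diol, via cyclic sodium alkenylalanate 5 (not isolated)
Conditions: NaAlH2(OCH2CH2OMe)2, THF, 0 °C → rt; then I2, −78 → 0 °C; aq. Na2S2O3 and Rochelle salt work-up
Reagents that add atoms: iodine, II; sodium bis(2-methoxyethoxy)aluminium dihydride, [Na+].COCCO[AlH2-]OCCOC (its aluminium, sodium and alkoxy groups stand in 5 only; 6 keeps one hydride hydrogen)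
Why: Trans-hydroalumination of a propargylic alkoxide (hydride to the near alkyne carbon, aluminium held on the far carbon in the five-membered oxaluminacycle 5, cis to the bound CH2O group) followed by iodinolysis with retention is the standard route to (Z)-3-iodoallylic alcohols, so 6 should form with iodine cis to the CH2OH on the other alkene carbon and the two CH2OH groups trans.

**Step 4**
Reactants: 3 (3E,7E)-4,8,12-trimethyltrideca-1,3,7,11-tetraene; 6 (Z)-2-iodobut-2-ene-1,4-diol
Product: 8 (2E)-2-[(3E,7E)-4,8,12-trimethyltrideca-3,7,11-trien-1-yl]but-2-ene-1,4-diol, via B-homofarnesyl-9-BBN 7 (not isolated)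
Conditions: 9-BBN, THF, 0 °C → rt; then 6, PdCl2(dppf) (dppf = 1,1'-bis(diphenylphosphino)ferrocene), AsPh3, Cs2CO3, DMF/H2O, rt
Reagents that add atoms: 9-borabicyclo[3.3.1]nonane, [H]B1C2CCCC1CCC2 (boron and its ring stand in 7 only; 8 keeps its hydrogen)
Why: 9-BBN should hydroborate only the monosubstituted terminus of the diene of 3 (anti-Markovnikov, the trisubstituted alkenes being too hindered) and the B-alkyl Suzuki–Miyaura coupling replaces iodine with retention of alkene geometry, which places the chain cis to the distal CH2OH and keeps the two CH2OH groups trans (2E), free hydroxyls being tolerated by this coupling.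

**Step 5**
Reactants: 8 (2E)-2-[(3E,7E)-4,8,12-trimethyltrideca-3,7,11-trien-1-yl]but-2-ene-1,4-diol
Product: 9 (2E)-2-{(3E)-4-methyl-6-[(1S)-2,6,6-trimethylcyclohex-2-en-1-yl]hex-3-en-1-yl}but-2-ene-1,4-diol
Conditions: squalene–hopene cyclase variant (terpene cyclase of the protonation-initiated type, Alicyclobacillus acidocaldarius enzyme expressed in E. coli, whole cells or purified enzyme), citrate buffer pH 6.0, 0.2% Triton X-100, 30 °C
Reagents that add atoms: none
Why: Proposed new method: the catalytic aspartic acid of the cyclase protonates C14 of the terminal isopropylidene group of 8, the tertiary cation at C15 is captured by C10 of the C10=C11 alkene held in a chair fold, and the resulting ring cation at C11 loses a proton from C12 to an active-site base, which gives the endocyclic trisubstituted alkene of 9. The closest known reaction type is the monocyclisation of acyclic polyprenoids such as squalene and geranylacetone by squalene–hopene cyclase variants in which the cascade is interrupted after the first ring. The one ring is closed in the 6-endo-trig mode with respect to the C10=C11 alkene (both alkene carbons end up in the ring, Markovnikov sense), forming the bond from the ring CH to the gem-dimethyl carbon. The only new stereocentre (ring C1, S) is controlled by the enzyme, whose pre-folding template fixes which face of C10 meets the cation; this is the sense native to this enzyme family. The step needs site selectivity for one of four alkenes, arrest after one ring, and loss of the ring CH2 proton instead of a methyl proton or the proton at ring C1. The first is secured by the substrate, whose diol head group cannot enter the lipophilic cavity and anchors at its mouth so that only the distal isopropylidene reaches the acid (the C2=C3 alkene is also electron-poor), and the other two by the choice of variant (a small residue in place of the aromatic residue that stabilises the second-ring cation and a base placed over C12).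

**Step 6**
Reactants: 9 (2E)-2-{(3E)-4-methyl-6-[(1S)-2,6,6-trimethylcyclohex-2-en-1-yl]hex-3-en-1-yl}but-2-ene-1,4-diol
Product: 10 (2E)-2-{(3E)-4-methyl-6-[(1S)-2,6,6-trimethylcyclohex-2-en-1-yl]hex-3-en-1-yl}but-2-ene-1,4-diyl diacetate
Conditions: Ac2O, pyridine, 4-(dimethylamino)pyridine (cat.), CH2Cl2, 0 °C → rt
Reagents that add atoms: acetic anhydride, CC(=O)OC(C)=O
Why: Acylation of the two primary allylic alcohols with acetic anhydride under nucleophilic catalysis should be complete and touches neither the stereocentre nor the alkenes.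

**Compound list**
1 | (2E,6E)-farnesol | CC(C)=CCC/C(C)=C/CC/C(C)=C/CO | starting material
2 | (2E,6E)-farnesal | CC(C)=CCC/C(C)=C/CC/C(C)=C/C=O | intermediate
3 | (3E,7E)-4,8,12-trimethyltrideca-1,3,7,11-tetraene | CC(C)=CCC/C(C)=C/CC/C(C)=C/C=C | intermediate
4 | 2-butyne-1,4-diol | OCC#CCO | starting material
5 | cyclic sodium alkenylalanate (sodium 4-(hydroxymethyl)-2,2-bis(2-methoxyethoxy)-2,5-dihydro-1,2-oxaluminol-2-uide) | [Na+].COCCO[Al-]1(OCCOC)OCC=C1CO | intermediate
6 | (Z)-2-iodobut-2-ene-1,4-diol | OC/C=C(\I)CO | intermediate
7 | 9-[(3E,7E)-4,8,12-trimethyltrideca-3,7,11-trien-1-yl]-9-borabicyclo[3.3.1]nonane | CC(C)=CCC/C(C)=C/CC/C(C)=C/CCB1C2CCCC1CCC2 | intermediate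
8 | (2E)-2-[(3E,7E)-4,8,12-trimethyltrideca-3,7,11-trien-1-yl]but-2-ene-1,4-diol | OC/C=C(\CC/C=C(\C)CC/C=C(\C)CCC=C(C)C)CO | intermediate
9 | (2E)-2-{(3E)-4-methyl-6-[(1S)-2,6,6-trimethylcyclohex-2-en-1-yl]hex-3-en-1-yl}but-2-ene-1,4-diol | OC/C=C(\CC/C=C(\C)CC[C@@H]1C(C)=CCCC1(C)C)CO | intermediate
10 | (2E)-2-{(3E)-4-methyl-6-[(1S)-2,6,6-trimethylcyclohex-2-en-1-yl]hex-3-en-1-yl}but-2-ene-1,4-diyl diacetate | CC(=O)OC/C=C(\CC/C=C(\C)CC[C@@H]1C(C)=CCCC1(C)C)COC(C)=O | target

**Step count and risks**
Total steps: 6. Longest linear sequence: 5 (steps 1, 2, 4, 5, 6; step 3 makes the coupling partner).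

Steps most likely to fail:

1. Step 5 (carries the label). What may go wrong: the cation cascade may run on into a second ring, or be quenched by water or by a hydroxyl of the head group. The proton may be lost from the ring methyl or from ring C1 instead of the ring CH2. The diol may also bind unproductively so that conversion stays low. Fallback (known reaction types; sets out from 6 and returns at 9): the ring is built first with chirality transfer and the chain is joined to 6 afterwards. Commercial 2,4,4-trimethylcyclohex-2-en-1-one F1 is reduced by Corey–Bakshi–Shibata reduction (BH3·SMe2, (S)-1-methyl-3,3-diphenyltetrahydro-1H,3H-pyrrolo[1,2-c][1,3,2]oxazaborole as catalyst, THF, −20 °C) to (1R)-2,4,4-trimethylcyclohex-2-en-1-ol F2, the methyl-bearing alkenyl carbon acting as the large group. Johnson–Claisen rearrangement (MeC(OEt)3, EtCO2H cat., 140 °C) should then transfer the carbinol chirality suprafacially to the carbon next to the gem-dimethyl group and give ethyl 2-[(1S)-2,6,6-trimethylcyclohex-2-en-1-yl]acetate F3, with the ring alkene already in its final place. Reduction with LiAlH4 (Et2O, 0 °C) gives 2-[(1S)-2,6,6-trimethylcyclohex-2-en-1-yl]ethan-1-ol F4, and I2, PPh3 and imidazole (CH2Cl2) give (6S)-6-(2-iodoethyl)-1,5,5-trimethylcyclohex-1-ene F5. Displacement with LiC≡CH·H2NCH2CH2NH2 in DMSO gives (6S)-6-(but-3-yn-1-yl)-1,5,5-trimethylcyclohex-1-ene F6. Zirconium-catalysed methylalumination (Me3Al, Cp2ZrCl2, CH2Cl2; syn addition) gives dimethyl{(1E)-2-methyl-4-[(1S)-2,6,6-trimethylcyclohex-2-en-1-yl]but-1-en-1-yl}alumane F7, which is coupled in the same flask with vinyl bromide (Pd(PPh3)4, ZnCl2, THF) to (6S)-1,5,5-trimethyl-6-[(3E)-3-methylhexa-3,5-dien-1-yl]cyclohex-1-ene F8. Hydroboration with 9-BBN gives 9-{(3E)-4-methyl-6-[(1S)-2,6,6-trimethylcyclohex-2-en-1-yl]hex-3-en-1-yl}-9-borabicyclo[3.3.1]nonane F9, and Suzuki–Miyaura coupling with 6 under the conditions of step 4 should give 9.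

2. Step 4. What may go wrong: hydroboration of the diene terminus may be accompanied by addition at the internal diene position, and transfer of the primary alkyl group from boron may be slow beside the unprotected diol, so that reduction of the C–I bond of 6 competes. Fallback (sets out from 1 and 6, returns at 8): the C16 nucleophile is made by alkylative one-carbon homologation instead of olefination and hydroboration. Alcohol 1 is converted with PBr3 (Et2O, 0 °C) into (2E,6E)-farnesyl bromide F10. Deborylative alkylation with bis(4,4,5,5-tetramethyl-1,3,2-dioxaborolan-2-yl)methane and NaOtBu (THF, rt) gives 4,4,5,5-tetramethyl-2-[(3E,7E)-4,8,12-trimethyltrideca-3,7,11-trien-1-yl]-1,3,2-dioxaborolane F11. This is coupled with 6 (Pd(OAc)2, 2-dicyclohexylphosphino-2',6'-diisopropoxybiphenyl, K3PO4, toluene/H2O, 80 °C) to give 8.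

3. Step 3. What may go wrong: protonolysis of the alkenylalanate before iodinolysis (which gives the iodine-free alkene), over-reduction, or incomplete iodinolysis on the unprotected diol. Fallback (sets out from 4, returns at 6): ruthenium-catalysed trans-hydrostannation of 4 (Bu3SnH, [Cp*RuCl]4 cat., CH2Cl2, rt), directed by the propargylic hydroxyl, should give (Z)-2-(tributylstannyl)but-2-ene-1,4-diol F12. Iododestannylation with retention (I2, CH2Cl2, 0 °C) then gives 6.

**Further compounds**
F1 | step 5 | 2,4,4-trimethylcyclohex-2-en-1-one | CC1=CC(C)(C)CCC1=O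
F2 | step 5 | (1R)-2,4,4-trimethylcyclohex-2-en-1-ol | CC1=CC(C)(C)CC[C@H]1O
F3 | step 5 | ethyl 2-[(1S)-2,6,6-trimethylcyclohex-2-en-1-yl]acetate | CCOC(=O)C[C@@H]1C(C)=CCCC1(C)C
F4 | step 5 | 2-[(1S)-2,6,6-trimethylcyclohex-2-en-1-yl]ethan-1-ol | OCC[C@@H]1C(C)=CCCC1(C)C
F5 | step 5 | (6S)-6-(2-iodoethyl)-1,5,5-trimethylcyclohex-1-ene | ICC[C@@H]1C(C)=CCCC1(C)C
F6 | step 5 | (6S)-6-(but-3-yn-1-yl)-1,5,5-trimethylcyclohex-1-ene | C#CCC[C@@H]1C(C)=CCCC1(C)C
F7 | step 5 | dimethyl{(1E)-2-methyl-4-[(1S)-2,6,6-trimethylcyclohex-2-en-1-yl]but-1-en-1-yl}alumane | C[Al](C)/C=C(\C)CC[C@@H]1C(C)=CCCC1(C)C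
F8 | step 5 | (6S)-1,5,5-trimethyl-6-[(3E)-3-methylhexa-3,5-dien-1-yl]cyclohex-1-ene | C=C/C=C(\C)CC[C@@H]1C(C)=CCCC1(C)C
F9 | step 5 | 9-{(3E)-4-methyl-6-[(1S)-2,6,6-trimethylcyclohex-2-en-1-yl]hex-3-en-1-yl}-9-borabicyclo[3.3.1]nonane | B2(C3CCCC2CCC3)CC/C=C(\C)CC[C@@H]1C(C)=CCCC1(C)C
F10 | step 4 | (2E,6E)-farnesyl bromide | CC(C)=CCC/C(C)=C/CC/C(C)=C/CBr
F11 | step 4 | 4,4,5,5-tetramethyl-2-[(3E,7E)-4,8,12-trimethyltrideca-3,7,11-trien-1-yl]-1,3,2-dioxaborolane | CC(C)=CCC/C(C)=C/CC/C(C)=C/CCB1OC(C)(C)C(C)(C)O1
F12 | step 3 | (Z)-2-(tributylstannyl)but-2-ene-1,4-diol | OC/C=C(\[Sn](CCCC)(CCCC)CCCC)CO
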